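**Strategy**

The route rests on closing the cyclopentane (ring A, C1–C5) at C2–C3, its only edge without a substituent, flanked by the quaternary C1 and the carbinol C4. Both methylenes are traced back to vinyl CH termini of like polarity, so ring-closing metathesis of an acyclic 1,6-dien-3-one forms ring A in one operation and leaves C4 as an enone carbonyl that then steers the C5 aldol, the C2=C3 reduction and the isopropyl addition. The precursor holds only two stereocentres (C1, C10), set on a butenolide template. Ring B (cycloheptane) is closed last at C8–C9 by a Nozaki–Hiyama–Kishi reaction.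

Key step: step 7

Remark on numbering: C1 = quaternary carbon bearing CH3; C2, C3 = CH2 of ring A; C4 = C(OH)(isopropyl); C5 = ring-fusion CH; C6 = CH–O-acyl; C7 = CH2; C8 = C(=CH2); C9, C10 = CH–OH (C10 bonded to C1, C9 to C8).
Abbreviations: PMB = 4-methoxybenzyl; TBS = tert-butyldimethylsilyl.
Assumption: compounds 1, 2 and 13 are bought, and the ProPhenol ligand enantiomer used in step 1 is the one that gives the (S)-carbinol.

**Route**

Step 1
Reactants: 1 2-[(4-methoxybenzyl)oxy]acetaldehyde; 2 methyl propiolate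
Product: 4 methyl (4S)-4-hydroxy-5-(PMBO)pent-2-ynoate, via alkynylzinc 3 (not isolated)
Conditions: Me2Zn (3 equiv), ProPhenol ligand (10 mol%), Ph3PO (20 mol%), toluene, 4 °C; then H2O
Reagents that add atoms: dimethylzinc C[Zn]C (CH3Zn unit in 3 only)
Why: Catalytic enantioselective alkynylation of an aldehyde (zinc–ProPhenol alkynylzinc addition), in which dimethylzinc metalates the propiolate and the chiral dinuclear zinc complex delivers the alkynyl group to one aldehyde face, which should set C10 as (S), the centre from which all others are relayed.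

Step 2
Reactants: 4 methyl (4S)-4-hydroxy-5-(PMBO)pent-2-ynoate
Product: 6 (5S)-5-[(PMBO)methyl]-4-methylfuran-2(5H)-one, via Z-hydroxy enoate 5 (not isolated)
Conditions: Me2CuLi (2.5 equiv, from MeLi and CuI), THF, −78 °C; then H2O, rt
Reagents that add atoms: lithium dimethylcuprate [Li+].C[Cu-]C
Why: syn-Carbocupration of the ynoate (cuprate conjugate addition) places CH3 and copper cis, so protonation gives the (Z)-enoate 5, whose C10 hydroxyl is cis to the ester and lactonises at once to the butenolide without touching C10.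

Step 3
Reactants: 6 (5S)-5-[(PMBO)methyl]-4-methylfuran-2(5H)-one
Product: 8 (4R,5S)-5-[(PMBO)methyl]-4-methyl-4-vinyldihydrofuran-2(3H)-one, via silyl ketene acetal 7 (not isolated)
Conditions: vinylMgBr (3 equiv), CuBr·SMe2 (20 mol%), Me3SiCl (3 equiv), THF, −78 → −30 °C; then 1 M HCl
Reagents that add atoms: vinylmagnesium bromide C=C[Mg]Br; chlorotrimethylsilane C[Si](C)(C)Cl (silyl group in 7 only)
Why: Copper-catalysed, silyl-chloride-accelerated conjugate addition of a Grignard reagent, in which the vinyl group should enter the butenolide face anti to the CH2OPMB group on C10 and so create the quaternary C1 (vinyl trans, methyl cis to that group), the ketene acetal 7 being hydrolysed on work-up.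

Step 4
Reactants: 8 (4R,5S)-5-[(PMBO)methyl]-4-methyl-4-vinyldihydrofuran-2(3H)-one
Product: 9 (3R,4S)-4-hydroxy-N-methoxy-5-(PMBO)-N,3-dimethyl-3-vinylpentanamide
Conditions: MeNH(OMe)·HCl, Me3Al, CH2Cl2, 0 °C → rt; then H2O
Reagents that add atoms: N,O-dimethylhydroxylamine hydrochloride CNOC.Cl
Why: Aluminium amide aminolysis of the lactone (Weinreb amide formation) opens the ring at the acyl C–O bond, leaves C1 and C10 untouched and puts C4 at the oxidation level that accepts exactly one vinyl nucleophile.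

Step 5
Reactants: 9 (3R,4S)-4-hydroxy-N-methoxy-5-(PMBO)-N,3-dimethyl-3-vinylpentanamide
Product: 10 (3R,4S)-4-(TBSO)-N-methoxy-5-(PMBO)-N,3-dimethyl-3-vinylpentanamide
Conditions: TBSOTf, 2,6-lutidine, CH2Cl2, −78 → 0 °C
Reagents that add atoms: tert-butyldimethylsilyl trifluoromethanesulfonate CC(C)(C)[Si](C)(C)OS(=O)(=O)C(F)(F)F
Why: Silylation of the hindered secondary hydroxyl with the silyl triflate blocks relactonisation and later lactol formation, and the non-chelating silyl ether is needed for the stereocontrol in step 15.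

Step 6
Reactants: 10 (3R,4S)-4-(TBSO)-N-methoxy-5-(PMBO)-N,3-dimethyl-3-vinylpentanamide
Product: 11 (5R,6S)-6-(TBSO)-7-(PMBO)-5-methyl-5-vinylhept-1-en-3-one
Conditions: vinylMgBr, THF, 0 °C; then cold 1 M HCl
Reagents that add atoms: vinylmagnesium bromide C=C[Mg]Br
Why: Grignard addition to a Weinreb amide stops at the ketone because the five-membered magnesium chelate survives until the acidic quench, which gives the acryloyl unit (C3–C4) of the 1,6-dien-3-one.

Step 7
Reactants: 11 (5R,6S)-6-(TBSO)-7-(PMBO)-5-methyl-5-vinylhept-1-en-3-one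
Product: 12 (4R)-4-[(1S)-1-(TBSO)-2-(PMBO)ethyl]-4-methylcyclopent-2-en-1-one
Conditions: second-generation Grubbs catalyst (5 mol%), CH2Cl2 (0.01 M), 40 °C
Reagents that add atoms: none
Why: The ruthenium alkylidene engages one terminal alkene, and [2+2] cycloaddition with the second alkene followed by cycloreversion of the ruthenacyclobutane joins C2 to C3 and expels ethene, whose loss makes the closure irreversible. The closest known reaction type is the ring-closing metathesis of 1,6-dien-3-ones to 4,4-disubstituted cyclopent-2-enones. Ring A closes as a five-membered ring through an intramolecular metallacycle in which the three-atom tether C1–C5–C4 links the two alkenes, helped by the gem-disubstitution at C1. No stereocentre is formed: C1 and C10 pass through unchanged and the cis geometry of C2=C3 is fixed by the ring. The step needs ring closure to outrun cross-metathesis of the electron-poor acryloyl group, which high dilution and the absence of any third alkene in 11 should secure. The CH2–CH2 edge of ring A thus arises without polar activation at either neopentyl-type position.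

Step 8
Reactants: 13 3-bromobut-3-en-1-ol
Product: 14 3-bromobut-3-enal
Conditions: Dess–Martin periodinane, CH2Cl2, 0 °C; filtered cold and used at once
Reagents that add atoms: none
Why: Dess–Martin oxidation of the homoallylic alcohol under non-basic conditions should give the β,γ-unsaturated aldehyde without migration of the double bond into conjugation.

Step 9
Reactants: 12 (4R)-4-[(1S)-1-(TBSO)-2-(PMBO)ethyl]-4-methylcyclopent-2-en-1-one; 14 3-bromobut-3-enal
Product: 16 (4S,5S)-5-[(1S)-3-bromo-1-hydroxybut-3-en-1-yl]-4-[(1S)-1-(TBSO)-2-(PMBO)ethyl]-4-methylcyclopent-2-en-1-one, via lithium dienolate 15 (not isolated)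
Conditions: LDA, THF, −78 °C; then 14; AcOH, −78 °C
Reagents that add atoms: lithium diisopropylamide [Li+].CC(C)[N-]C(C)C (lithium in 15 only)
Why: Lithium enolate aldol addition, in which only C5 can be deprotonated (C3 is vinylic, C1 quaternary), the aldehyde should approach the dienolate face anti to the bulky silyloxyalkyl group on C1 (new C5–C6 bond cis to the methyl), and the ring-fixed (E)-enolate should react through a chair Zimmerman–Traxler transition state to give the anti aldol, (S) at C5 and C6.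

Step 10
Reactants: 16 (4S,5S)-5-[(1S)-3-bromo-1-hydroxybut-3-en-1-yl]-4-[(1S)-1-(TBSO)-2-(PMBO)ethyl]-4-methylcyclopent-2-en-1-one
Product: 17 (2S,3S)-2-[(1S)-3-bromo-1-hydroxybut-3-en-1-yl]-3-[(1S)-1-(TBSO)-2-(PMBO)ethyl]-3-methylcyclopentan-1-one
Conditions: [(Ph3P)CuH]6 (0.5 equiv), H2O (3 equiv), benzene/THF, rt
Reagents that add atoms: none
Why: Copper hydride conjugate reduction (hydride to C2, protonation of the copper enolate at C3) saturates the C2=C3 bond chemoselectively under neutral conditions, so the vinyl bromide, the β-hydroxy ketone and C5 are left alone.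

Step 11
Reactants: 17 (2S,3S)-2-[(1S)-3-bromo-1-hydroxybut-3-en-1-yl]-3-[(1S)-1-(TBSO)-2-(PMBO)ethyl]-3-methylcyclopentan-1-one
Product: 18 (1R,2S,3S)-2-[(1S)-3-bromo-1-hydroxybut-3-en-1-yl]-3-[(1S)-1-(TBSO)-2-(PMBO)ethyl]-3-methyl-1-(propan-2-yl)cyclopentan-1-ol
Conditions: iPrMgCl (4 equiv) premixed with CeCl3 (4 equiv), THF, −78 → −40 °C; then H2O
Reagents that add atoms: isopropylmagnesium chloride CC(C)[Mg]Cl
Why: Organocerium 1,2-addition, weakly basic so that enolisation, retro-aldol and bromine–metal exchange are avoided, in which the isopropyl group should attack the cyclopentanone face opposite to the C5 side chain and the C1 methyl (both on the other face) and give (R) at C4 with the hydroxyl cis to the C5–C6 bond.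

Step 12
Reactants: 18 (1R,2S,3S)-2-[(1S)-3-bromo-1-hydroxybut-3-en-1-yl]-3-[(1S)-1-(TBSO)-2-(PMBO)ethyl]-3-methyl-1-(propan-2-yl)cyclopentan-1-ol
Product: 19 (1S)-3-bromo-1-{(1S,2S,5R)-2-[(1S)-1-(TBSO)-2-(PMBO)ethyl]-5-hydroxy-2-methyl-5-(propan-2-yl)cyclopentyl}but-3-en-1-yl 3-methylbutanoate
Conditions: 3-methylbutanoyl chloride, pyridine, DMAP (10 mol%), CH2Cl2, 0 °C → rt
Reagents that add atoms: 3-methylbutanoyl chloride CC(C)CC(=O)Cl
Why: Nucleophile-catalysed acylation distinguishes the secondary C6 hydroxyl from the tertiary C4 hydroxyl on steric grounds and installs the ester of the target.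

Step 13
Reactants: 19 (1S)-3-bromo-1-{(1S,2S,5R)-2-[(1S)-1-(TBSO)-2-(PMBO)ethyl]-5-hydroxy-2-methyl-5-(propan-2-yl)cyclopentyl}but-3-en-1-yl 3-methylbutanoate
Product: 20 (1S)-3-bromo-1-{(1S,2S,5R)-2-[(1S)-1-(TBSO)-2-hydroxyethyl]-5-hydroxy-2-methyl-5-(propan-2-yl)cyclopentyl}but-3-en-1-yl 3-methylbutanoate
Conditions: DDQ, CH2Cl2/pH 7 buffer (10:1), 0 °C
Reagents that add atoms: none
Why: Oxidative cleavage of the 4-methoxybenzyl ether (benzylic hydride abstraction by DDQ, hydrolysis of the oxocarbenium ion) frees the primary C9 hydroxyl while silyl ether, ester, vinyl bromide and tertiary alcohol are inert.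

Step 14
Reactants: 20 (1S)-3-bromo-1-{(1S,2S,5R)-2-[(1S)-1-(TBSO)-2-hydroxyethyl]-5-hydroxy-2-methyl-5-(propan-2-yl)cyclopentyl}but-3-en-1-yl 3-methylbutanoate
Product: 21 (1S)-3-bromo-1-{(1S,2S,5R)-2-[(1S)-1-(TBSO)-2-oxoethyl]-5-hydroxy-2-methyl-5-(propan-2-yl)cyclopentyl}but-3-en-1-yl 3-methylbutanoate
Conditions: Dess–Martin periodinane, CH2Cl2, 0 °C → rt
Reagents that add atoms: none
Why: Dess–Martin oxidation converts the primary alcohol into the α-silyloxy aldehyde, the tertiary alcohol cannot be oxidised, and no lactol can form because the C4 hydroxyl and the C1 side chain lie on opposite faces of ring A.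

Step 15
Reactants: 21 (1S)-3-bromo-1-{(1S,2S,5R)-2-[(1S)-1-(TBSO)-2-oxoethyl]-5-hydroxy-2-methyl-5-(propan-2-yl)cyclopentyl}but-3-en-1-yl 3-methylbutanoate
Product: 23 (1R,3aS,4S,5R,8S,8aS)-4-(TBSO)-1,5-dihydroxy-3a-methyl-6-methylidene-1-(propan-2-yl)decahydroazulen-8-yl 3-methylbutanoate, via alkenylchromium 22 (not isolated)
Conditions: CrCl2 (10 equiv), NiCl2 (10 mol%), DMSO/THF, rt, 0.003 M; then H2O
Reagents that add atoms: chromium dichloride [Cr+2].[Cl-].[Cl-] (CrCl2 unit in 22 only)
Why: Intramolecular Nozaki–Hiyama–Kishi reaction, in which oxidative addition of the C8–Br bond to zerovalent nickel, transmetalation to trivalent chromium and addition of alkenylchromium 22 to the aldehyde close the seven-membered ring B at C8–C9 (7-exo-trig at the carbonyl) and create the exocyclic methylene and the allylic C9 hydroxyl together, and attack anti to the C10–O bond with the silyloxy group pseudo-equatorial (Felkin–Anh) should give the 9,10-cis arrangement, (R) at C9.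

Step 16
Reactants: 23 (1R,3aS,4S,5R,8S,8aS)-4-(TBSO)-1,5-dihydroxy-3a-methyl-6-methylidene-1-(propan-2-yl)decahydroazulen-8-yl 3-methylbutanoate
Product: 24 (1R,3aS,4S,5R,8S,8aS)-1,4,5-trihydroxy-3a-methyl-6-methylidene-1-(propan-2-yl)decahydroazulen-8-yl 3-methylbutanoate
Conditions: HF·pyridine, pyridine, THF, 0 °C → rt
Reagents that add atoms: none
Why: Fluoride cleavage of the Si–O bond under buffered conditions should leave the ester, the tertiary and allylic alcohols and the 1,1-disubstituted alkene untouched.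

**Compound list**

1 | 2-[(4-methoxybenzyl)oxy]acetaldehyde | O=CCOCc1ccc(OC)cc1 | starting material
2 | methyl propiolate | C#CC(=O)OC | starting material
3 | methyl(3-methoxy-3-oxoprop-1-yn-1-yl)zinc | C[Zn]C#CC(=O)OC | intermediate
4 | methyl (4S)-4-hydroxy-5-(PMBO)pent-2-ynoate | COC(=O)C#C[C@H](O)COCc1ccc(OC)cc1 | intermediate
5 | methyl (2Z,4S)-4-hydroxy-5-(PMBO)-3-methylpent-2-enoate | COC(=O)/C=C(/C)[C@H](O)COCc1ccc(OC)cc1 | intermediate
6 | (5S)-5-[(PMBO)methyl]-4-methylfuran-2(5H)-one | O=C1C=C(C)[C@@H](COCc2ccc(OC)cc2)O1 | intermediate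
7 | trimethylsilyl ketene acetal of 8 (2-trimethylsilyloxy-4,5-dihydrofuran, ring carbons as in 8) | C[Si](C)(C)OC1=C[C@](C)(C=C)[C@@H](COCc2ccc(OC)cc2)O1 | intermediate
8 | (4R,5S)-5-[(PMBO)methyl]-4-methyl-4-vinyldihydrofuran-2(3H)-one | O=C1C[C@](C)(C=C)[C@@H](COCc2ccc(OC)cc2)O1 | intermediate
9 | (3R,4S)-4-hydroxy-N-methoxy-5-(PMBO)-N,3-dimethyl-3-vinylpentanamide | CON(C)C(=O)C[C@](C)(C=C)[C@H](O)COCc1ccc(OC)cc1 | intermediate
10 | (3R,4S)-4-(TBSO)-N-methoxy-5-(PMBO)-N,3-dimethyl-3-vinylpentanamide | CON(C)C(=O)C[C@](C)(C=C)[C@H](O[Si](C)(C)C(C)(C)C)COCc1ccc(OC)cc1 | intermediate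
11 | (5R,6S)-6-(TBSO)-7-(PMBO)-5-methyl-5-vinylhept-1-en-3-one | C=CC(=O)C[C@](C)(C=C)[C@H](O[Si](C)(C)C(C)(C)C)COCc1ccc(OC)cc1 | intermediate
12 | (4R)-4-[(1S)-1-(TBSO)-2-(PMBO)ethyl]-4-methylcyclopent-2-en-1-one | O=C1C=C[C@](C)([C@H](O[Si](C)(C)C(C)(C)C)COCc2ccc(OC)cc2)C1 | intermediate
13 | 3-bromobut-3-en-1-ol | OCCC(Br)=C | starting material
14 | 3-bromobut-3-enal | O=CCC(Br)=C | intermediate
15 | lithium cross-conjugated dienolate of 12 | [Li+].[O-]C1=C[C@@](C)([C@H](O[Si](C)(C)C(C)(C)C)COCc2ccc(OC)cc2)C=C1 | intermediate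
16 | (4S,5S)-5-[(1S)-3-bromo-1-hydroxybut-3-en-1-yl]-4-[(1S)-1-(TBSO)-2-(PMBO)ethyl]-4-methylcyclopent-2-en-1-one | O=C1C=C[C@](C)([C@H](O[Si](C)(C)C(C)(C)C)COCc2ccc(OC)cc2)[C@H]1[C@@H](O)CC(Br)=C | intermediate
17 | (2S,3S)-2-[(1S)-3-bromo-1-hydroxybut-3-en-1-yl]-3-[(1S)-1-(TBSO)-2-(PMBO)ethyl]-3-methylcyclopentan-1-one | O=C1CC[C@](C)([C@H](O[Si](C)(C)C(C)(C)C)COCc2ccc(OC)cc2)[C@H]1[C@@H](O)CC(Br)=C | intermediate
18 | (1R,2S,3S)-2-[(1S)-3-bromo-1-hydroxybut-3-en-1-yl]-3-[(1S)-1-(TBSO)-2-(PMBO)ethyl]-3-methyl-1-(propan-2-yl)cyclopentan-1-ol | CC(C)[C@]1(O)CC[C@](C)([C@H](O[Si](C)(C)C(C)(C)C)COCc2ccc(OC)cc2)[C@H]1[C@@H](O)CC(Br)=C | intermediate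
19 | (1S)-3-bromo-1-{(1S,2S,5R)-2-[(1S)-1-(TBSO)-2-(PMBO)ethyl]-5-hydroxy-2-methyl-5-(propan-2-yl)cyclopentyl}but-3-en-1-yl 3-methylbutanoate | CC(C)[C@]1(O)CC[C@](C)([C@H](O[Si](C)(C)C(C)(C)C)COCc2ccc(OC)cc2)[C@H]1[C@@H](OC(=O)CC(C)C)CC(Br)=C | intermediate
20 | (1S)-3-bromo-1-{(1S,2S,5R)-2-[(1S)-1-(TBSO)-2-hydroxyethyl]-5-hydroxy-2-methyl-5-(propan-2-yl)cyclopentyl}but-3-en-1-yl 3-methylbutanoate | CC(C)[C@]1(O)CC[C@](C)([C@H](O[Si](C)(C)C(C)(C)C)CO)[C@H]1[C@@H](OC(=O)CC(C)C)CC(Br)=C | intermediate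
21 | (1S)-3-bromo-1-{(1S,2S,5R)-2-[(1S)-1-(TBSO)-2-oxoethyl]-5-hydroxy-2-methyl-5-(propan-2-yl)cyclopentyl}but-3-en-1-yl 3-methylbutanoate | CC(C)[C@]1(O)CC[C@](C)([C@H](O[Si](C)(C)C(C)(C)C)C=O)[C@H]1[C@@H](OC(=O)CC(C)C)CC(Br)=C | intermediate
22 | alkenylchromium dichloride from 21 (CrCl2 in place of Br at C8) | CC(C)[C@]1(O)CC[C@](C)([C@H](O[Si](C)(C)C(C)(C)C)C=O)[C@H]1[C@@H](OC(=O)CC(C)C)CC(=C)[Cr](Cl)Cl | intermediate
23 | (1R,3aS,4S,5R,8S,8aS)-4-(TBSO)-1,5-dihydroxy-3a-methyl-6-methylidene-1-(propan-2-yl)decahydroazulen-8-yl 3-methylbutanoate | C=C1C[C@H](OC(=O)CC(C)C)[C@@H]2[C@](C)(CC[C@@]2(O)C(C)C)[C@H](O[Si](C)(C)C(C)(C)C)[C@@H]1O | intermediate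
24 | (1R,3aS,4S,5R,8S,8aS)-1,4,5-trihydroxy-3a-methyl-6-methylidene-1-(propan-2-yl)decahydroazulen-8-yl 3-methylbutanoate (CNP0204264.1) | C=C1C[C@H](OC(=O)CC(C)C)[C@@H]2[C@](C)(CC[C@@]2(O)C(C)C)[C@H](O)[C@@H]1O | target

**Step count and risks**

Total step count: 16 (15 in the main line plus step 8 for aldehyde 14). Longest linear sequence: 15 steps (steps 1–7 and 9–16).

Steps most likely to fail:

1. Step 3. The conjugate addition may be too slow at the fully substituted β-carbon, so that 1,2-addition or enolisation takes over. The fallback sets out from 6 and comes back at 8, and replaces the polar addition by a radical one that is less sensitive to crowding. Irradiation of 6 in 1,3-dioxolane with benzophenone (10 mol%, 350 nm) should add the 1,3-dioxolan-2-yl radical (Giese-type) anti to the CH2OPMB group and give (4S,5S)-4-(1,3-dioxolan-2-yl)-5-[(PMBO)methyl]-4-methyldihydrofuran-2(3H)-one F1, a masked C2 aldehyde. Aqueous HCl in THF would unmask (2S,3S)-2-[(PMBO)methyl]-3-methyl-5-oxotetrahydrofuran-3-carbaldehyde F2, and Wittig methylenation (Ph3P=CH2, THF, 0 °C) of the non-enolisable aldehyde would return 8.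

2. Step 9. Simple diastereoselection (anti versus syn at C6) of the lithium aldol may be poor, and the labile aldehyde may be lost to proton transfer.

3. Step 15. The ring closure may show the wrong facial selectivity at C9, or intermolecular coupling may compete. The fallback sets out from 21 and comes back at 23, and sets C9 by reduction instead of by the cyclisation. The same cyclisation would give the C9 epimer (1R,3aS,4S,5S,8S,8aS)-4-(TBSO)-1,5-dihydroxy-3a-methyl-6-methylidene-1-(propan-2-yl)decahydroazulen-8-yl 3-methylbutanoate F3. Dess–Martin oxidation of the allylic alcohol would give the α-methylene ketone (1R,3aS,4S,8S,8aS)-4-(TBSO)-1-hydroxy-3a-methyl-6-methylidene-5-oxo-1-(propan-2-yl)decahydroazulen-8-yl 3-methylbutanoate F4. Luche reduction (NaBH4, CeCl3·7H2O, MeOH, −78 °C), with hydride approaching anti to the adjacent silyloxy group, should return 23.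

Further compounds
F1 | step 3 | (4S,5S)-4-(1,3-dioxolan-2-yl)-5-[(PMBO)methyl]-4-methyldihydrofuran-2(3H)-one | O=C1C[C@](C)(C2OCCO2)[C@@H](COCc3ccc(OC)cc3)O1
F2 | step 3 | (2S,3S)-2-[(PMBO)methyl]-3-methyl-5-oxotetrahydrofuran-3-carbaldehyde | O=C1C[C@](C)(C=O)[C@@H](COCc2ccc(OC)cc2)O1
F3 | step 15 | (1R,3aS,4S,5S,8S,8aS)-4-(TBSO)-1,5-dihydroxy-3a-methyl-6-methylidene-1-(propan-2-yl)decahydroazulen-8-yl 3-methylbutanoate | C=C1C[C@H](OC(=O)CC(C)C)[C@@H]2[C@](C)(CC[C@@]2(O)C(C)C)[C@H](O[Si](C)(C)C(C)(C)C)[C@H]1O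
F4 | step 15 | (1R,3aS,4S,8S,8aS)-4-(TBSO)-1-hydroxy-3a-methyl-6-methylidene-5-oxo-1-(propan-2-yl)decahydroazulen-8-yl 3-methylbutanoate | C=C1C[C@H](OC(=O)CC(C)C)[C@@H]2[C@](C)(CC[C@@]2(O)C(C)C)[C@H](O[Si](C)(C)C(C)(C)C)C1=O
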